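The route disconnects ring B (O1, C2, C3, C4, C4a, C8a) at O1–C8a. The feature it exploits is that C8a is the acyl-like carbon of the enolised β-triketone ring A. After formal hydration of C3=C4, an O-to-O shift at C8a leads back to a five-membered dihydrofuran (O, C3, C4, C4a, C8a) bearing an ester on C3. An asymmetric phase-transfer Michael/O-alkylation of symmetric deoxycohumulone with methyl 2-bromoacrylate builds that ring and fixes C4a. In the key step MeMgBr turns the ester into the CMe2 alkoxide, which adds to C8a and expels the secondary oxygen. Two C–C bonds, C2 and the six-membered ring arise in one operation. Mesylation and elimination finish.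

Key step: step 3

Assumption: atom labels follow the chromene numbering of the target in all intermediates, and the pseudoenantiomer of the cinchona salt that leads to (R) at C4a is assigned by a test reaction.

Step 1
Reactants: 1 phlorisobutyrophenone; 2 prenyl bromide
Product: 3 deoxycohumulone
Conditions: 2 (2.1 equiv), KOH (2.2 equiv), H2O, 0 °C
Reagents that add atoms: none
Why: Phenolate C-alkylation (C-prenylation of an acylphloroglucinol in aqueous base) sends the soft allylic bromide to the two free ring carbons, creates no stereocentre and is held at the diprenyl stage by the stoichiometry and the low temperature.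

Step 2
Reactants: 3 deoxycohumulone; 4 methyl 2-bromoacrylate
Product: 6 methyl (2R,3aR)-6-hydroxy-5-isobutyryl-4-oxo-3a,7-diprenyl-2,3,3a,4-tetrahydrobenzofuran-2-carboxylate, via bromo ester 5 (not isolated)
Conditions: 4 (1.05 equiv), CsOH·H2O (2.2 equiv), O-allyl-N-(9-anthracenylmethyl)cinchoninium or -cinchonidinium bromide (10 mol %, the pseudoenantiomer that gives (R) at C4a), toluene/CH2Cl2, 4 Å MS, −50 to −20 °C; then 1 M HCl
Reagents that add atoms: none
Why: Asymmetric phase-transfer Michael addition followed by 5-exo-tet O-alkylation (Michael-initiated ring closure of the interrupted Feist–Bénary kind): the chiral ammonium–phenolate ion pair exposes one face of the two homotopic prenylated ring carbons to the acrylate and thereby sets C4a as R, the more charge-localised oxygen on C8a (not the chelated one on C5) then displaces bromide, and the base-labile ester carbon settles trans to the angular prenyl group, a centre that step 4 erases.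

Step 3
Reactants: 6 dihydrofuran ester
Product: 9 (3R,4aR)-3,7-dihydroxy-6-isobutyryl-2,2-dimethyl-4a,8-diprenyl-2,3,4,4a-tetrahydro-5H-chromen-5-one, via tertiary carbinol 7 (not isolated), via bicyclic ketal 8 (not isolated)
Conditions: MeMgBr (3.5 equiv), THF, −40 to 0 °C, then 50 °C; sat. aq NH4Cl, 0 °C
Reagents that add atoms: methylmagnesium bromide C[Mg]Br
Why: The first equivalent of MeMgBr only deprotonates the C7 enol, and the resulting magnesium β-triketonate shields C5, C7 and the isobutyryl carbonyl, so the next two equivalents add to the α-alkoxy ester (double Grignard addition) and give the tertiary alkoxide of 7. On warming, this alkoxide adds to the acyl-like carbon C8a of the vinylogous ester (5-exo-trig, anti to the angular prenyl group) to give the 2,7-dioxabicyclo[2.2.1]heptane adduct 8, which collapses by expelling the secondary oxygen, so that the five-membered ring (O, C3, C4, C4a, C8a) becomes the six-membered ring B (O1, C2, C3, C4, C4a, C8a). The closest known reaction types are base-induced 1,2-acyl migration in diol monoesters, ring enlargement by translactonisation, and the hydroxyisopropyl-dihydrofuran to hydroxy-dimethyl-dihydropyran rearrangement of furoquinolone-type vinylogous amides. No lasting stereocentre is made: no bond to C3 or C4a is broken, so both keep their configuration, and the transient centre at C8a is dictated by the bicyclic frame. The step needs the transfer to run towards the tertiary oxygen, which should be secured by the alkoxide medium, where the less basic and less hindered secondary magnesium alkoxide of 9 is the resting state, and by the cold quench that freezes the neutral product. The hindered O1–C2 bond is never made by substitution at a tertiary carbon, because O1 is the former ester carbonyl oxygen.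

Step 4
Reactants: 9 hydroxypyran
Product: 11 (4aR)-7-hydroxy-6-isobutyryl-2,2-dimethyl-4a,8-diprenyl-2H-chromen-5(4aH)-one, via mesylate 10 (not isolated)
Conditions: NaH (2.2 equiv), THF, 0 °C; MsCl (1.1 equiv), −20 °C; DBU (3 equiv), 60 °C; 1 M citric acid
Reagents that add atoms: methanesulfonyl chloride CS(=O)(=O)Cl (its atoms stay in 10 only)
Why: Chemoselective O-mesylation of the dianion (the secondary alkoxide far outruns the delocalised triketonate) followed by E2 elimination: C2 is quaternary, so only a C4 hydrogen can leave and the C3=C4 bond forms regiospecifically and necessarily cis within ring B, the C3 centre disappears and C4a is not touched.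

Compound list
1 | phlorisobutyrophenone, 2-methyl-1-(2,4,6-trihydroxyphenyl)propan-1-one | CC(C)C(=O)c1c(O)cc(O)cc1O | starting material
2 | prenyl bromide, 1-bromo-3-methylbut-2-ene | CC(C)=CCBr | starting material
3 | deoxycohumulone, 3,5-diprenylphlorisobutyrophenone | CC(C)C(=O)c1c(O)c(CC=C(C)C)c(O)c(CC=C(C)C)c1O | intermediate
4 | methyl 2-bromoacrylate | C=C(Br)C(=O)OC | starting material
5 | methyl 2-bromo-3-[(1R)-2,4-dihydroxy-5-isobutyryl-6-oxo-1,3-diprenylcyclohexa-2,4-dien-1-yl]propanoate, epimers at the bromine-bearing carbon | CC(C)=CCC1=C(O)[C@@](CC=C(C)C)(CC(Br)C(=O)OC)C(=O)C(C(=O)C(C)C)=C1O | intermediate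
6 | methyl (2R,3aR)-6-hydroxy-5-isobutyryl-4-oxo-3a,7-diprenyl-2,3,3a,4-tetrahydrobenzofuran-2-carboxylate, ester trans to the angular prenyl group | CC(C)=CCC1=C2O[C@@H](C(=O)OC)C[C@@]2(CC=C(C)C)C(=O)C(C(=O)C(C)C)=C1O | intermediate
7 | (2R,3aR)-6-hydroxy-2-(2-hydroxypropan-2-yl)-5-isobutyryl-3a,7-diprenyl-3,3a-dihydrobenzofuran-4(2H)-one | CC(C)=CCC1=C2O[C@@H](C(C)(C)O)C[C@@]2(CC=C(C)C)C(=O)C(C(=O)C(C)C)=C1O | intermediate
8 | bicyclic ketal adduct, 2,7-dioxabicyclo[2.2.1]heptane with both oxygens on C8a, drawn as the neutral dienol | CC(C)=CCC1=C(O)C(C(=O)C(C)C)=C(O)[C@]2(CC=C(C)C)C[C@H]3O[C@@]12OC3(C)C | intermediate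
9 | (3R,4aR)-3,7-dihydroxy-6-isobutyryl-2,2-dimethyl-4a,8-diprenyl-2,3,4,4a-tetrahydro-5H-chromen-5-one, 3-OH cis to the 4a-prenyl group | CC(C)=CCC1=C2OC(C)(C)[C@H](O)C[C@@]2(CC=C(C)C)C(=O)C(C(=O)C(C)C)=C1O | intermediate
10 | 3-methanesulfonate of 9, (3R,4aR) | CC(C)=CCC1=C2OC(C)(C)[C@H](OS(C)(=O)=O)C[C@@]2(CC=C(C)C)C(=O)C(C(=O)C(C)C)=C1O | intermediate
11 | (4aR)-7-hydroxy-6-isobutyryl-2,2-dimethyl-4a,8-diprenyl-2H-chromen-5(4aH)-one, CNP0119032.1 | CC(C)=CCC1=C2OC(C)(C)C=C[C@@]2(CC=C(C)C)C(=O)C(C(=O)C(C)C)=C1O | target

Total step count: 4. Longest linear sequence: 4 (1 → 3 → 6 → 9 → 11).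

Steps most likely to fail

Step 3. The O-to-O transfer may stall at the magnesium alkoxide stage, or the equilibrium may settle on the five-membered side. Prolonged heating with excess Grignard reagent may also erode the triketone. The fallback replaces equilibrium control by kinetic capture.
- The Grignard reaction of 6 is quenched at 0 °C, so that carbinol 7 is isolated.
- 7 is stirred with TESCl and imidazole in DMF at 40 °C. Imidazole shuttles the C8a unit between the two oxygens, and only the secondary hydroxyl released on the six-membered side is silylated. This should drain the mixture into the triethylsilyl ether F1.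
- HF·pyridine in THF then returns 9.
- The fallback sets out from 6 (through isolated 7) and comes back at 9.

Step 2. Facial discrimination within the ion pair may be poor, and ring closure may partly run through the C5 oxygen. The fallback replaces catalysis by a covalent auxiliary and separation.
- 3 is annulated with (−)-menthyl 2-bromoacrylate F2 and Cs2CO3 in MeCN at 0 °C. F2 is made from (−)-menthol and 2,3-dibromopropanoyl chloride with Et3N.
- The two esters that differ at C4a are diastereomers and are separated by crystallisation or chromatography.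
- The (3aR) menthyl ester F3 is taken into the conditions of step 3, where MeMgBr also removes the auxiliary.
- The fallback sets out from 3 and comes back at 9.

Step 4. Anti elimination may be slow because the mesylate has to turn axial beside the angular prenyl group. The enolate may also be sulfonylated in competition, and the ring oxygen may assist ionisation with ring contraction. The fallback removes the oxygen through the ketone instead of by E2.
- 9 is oxidised with Dess–Martin periodinane to the pyran-3-one F4, whose only enolisable position is C4.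
- KHMDS (2.1 equiv) and N-(5-chloro-2-pyridyl)bis(trifluoromethanesulfonimide) give the C3 enol triflate F5.
- Pd(OAc)2/PPh3 with HCO2H and Et3N in DMF at 60 °C reduces F5 to 11.
- The fallback sets out from 9 and comes back at 11.

Further compounds
F1 | step 3 | 3-O-triethylsilyl ether of 9 | CC(C)=CCC1=C2OC(C)(C)[C@H](O[Si](CC)(CC)CC)C[C@@]2(CC=C(C)C)C(=O)C(C(=O)C(C)C)=C1O
F2 | step 2 | (−)-menthyl 2-bromoacrylate | C=C(Br)C(=O)O[C@@H]1C[C@H](C)CC[C@H]1C(C)C
F3 | step 2 | (−)-menthyl (2R,3aR)-6-hydroxy-5-isobutyryl-4-oxo-3a,7-diprenyl-2,3,3a,4-tetrahydrobenzofuran-2-carboxylate | CC(C)=CCC1=C2O[C@@H](C(=O)O[C@@H]3C[C@H](C)CC[C@H]3C(C)C)C[C@@]2(CC=C(C)C)C(=O)C(C(=O)C(C)C)=C1O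
F4 | step 4 | (4aR)-7-hydroxy-6-isobutyryl-2,2-dimethyl-4a,8-diprenyl-4,4a-dihydro-2H-chromene-3,5-dione | CC(C)=CCC1=C2OC(C)(C)C(=O)C[C@@]2(CC=C(C)C)C(=O)C(C(=O)C(C)C)=C1O
F5 | step 4 | (4aR)-7-hydroxy-6-isobutyryl-2,2-dimethyl-5-oxo-4a,8-diprenyl-4a,5-dihydro-2H-chromen-3-yl trifluoromethanesulfonate | CC(C)=CCC1=C2OC(C)(C)C(OS(=O)(=O)C(F)(F)F)=C[C@@]2(CC=C(C)C)C(=O)C(C(=O)C(C)C)=C1O
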